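**Retrosynthetic overview**
- 17 ⇐ trans-hydroazulene enone 10. The C7 hydroxyl and the oxirane are added late: C4-OH-directed hydride delivery to C6, acylation, singlet-oxygen ene reaction (C7-OH, alkene moved to C8=C9), epoxidation of the open α face, hydrogenolysis.
- 10 ⇐ cis-decalin triol monomesylate 8 by a semipinacol 1,2-shift of the ring-fusion bond C1–C6 onto C5. Ring A (cyclohexane C1–C2–C3–C4–C5–C6) contracts to the cyclopentane C1–C2–C3–C4–C5, and ring B (cyclohexene C1–C6–C7–C8–C9–C10) expands to the cycloheptenone in the same event.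
- Enabling feature: in 8 the oxygens on C4, C5 and C6 and the C1 methyl all lie on one face of ring A. With the isopropyl group equatorial, the C5–OMs bond is equatorial and antiperiplanar to C6–C1. C4 and C6 carry no hydrogen, and C6 is an allylic carbinol (C7=C8 of ring B) whose push ends in a conjugated enone.
- 8 ⇐ linear dienone 4 (1,2-addition of isopropyl, OH-directed osmylation, mesylation) ⇐ commercial (S)-octalone 1 (dehydrogenation, 1,6-addition of methyl, dehydrogenation).
- Order of rings: both six-membered rings come with 1; the five- and seven-membered rings form together in step 7; the oxirane is formed last (step 11).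

Key step: step 7

Remark: locants C1–C10 are the daucane locants of the target and are carried back unchanged into the decalins: C1 = methyl-bearing fusion carbon, C4 = isopropyl carbinol, C5 = fusion CH, C6 = ester carbon, C7 = carbinol, C8/C9 = oxirane, C10 = CH2. β is the face of the C1 methyl group. Ketone 1 is assumed to be purchased as the enantiopure (S)-(+) form.

Step 1
Reactants: 1 (S)-4a-methyl-4,4a,5,6,7,8-hexahydronaphthalen-2(3H)-one
Product: 2 (S)-4a-methyl-4,4a,5,6-tetrahydronaphthalen-2(3H)-one
Conditions: chloranil, t-BuOH, reflux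
Reagents that add atoms: none
Why: Chloranil dehydrogenation of a 4-en-3-one-type enone removes hydride from the δ-carbon (C8) of the dienol, so the linear rather than the cross-conjugated dienone should form and the quaternary C1 is untouched.

Step 2
Reactants: 2 (S)-4a-methyl-4,4a,5,6-tetrahydronaphthalen-2(3H)-one
Product: 3 (4aS,7S)-4a,7-dimethyl-4,4a,5,6,7,8-hexahydronaphthalen-2(3H)-one
Conditions: MeMgBr, CuBr·SMe2 (10 mol %), THF, −40 to 0 °C; then 2 M HCl
Reagents that add atoms: methylmagnesium bromide C[Mg]Br
Why: Copper-catalysed 1,6-conjugate addition of a Grignard reagent to a linear dienone (the reaction used for 7-methyl steroids) should place the methyl on C8 mainly anti to the C1 methyl, the acidic work-up restores conjugation, and both C8 epimers are carried on because step 3 erases this centre.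

Step 3
Reactants: 3 (4aS,7S)-4a,7-dimethyl-4,4a,5,6,7,8-hexahydronaphthalen-2(3H)-one
Product: 4 (S)-4a,7-dimethyl-4,4a,5,6-tetrahydronaphthalen-2(3H)-one
Conditions: chloranil, t-BuOH, reflux
Reagents that add atoms: none
Why: A second chloranil dehydrogenation abstracts the tertiary C8 hydride of the dienol, which the flexible bicycle can turn axial in either epimer, so both epimers of 3 converge on one dienone with C7=C8 in place.

Step 4
Reactants: 4 (S)-4a,7-dimethyl-4,4a,5,6-tetrahydronaphthalen-2(3H)-one
Product: 5 (2R,4aS)-2-isopropyl-4a,7-dimethyl-2,3,4,4a,5,6-hexahydronaphthalen-2-ol (C4-OH β)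
Conditions: i-PrMgCl, LaCl3·2LiCl, THF, 0 °C; pH 7 buffer
Reagents that add atoms: isopropylmagnesium chloride CC(C)[Mg]Cl
Why: Lanthanide-mediated 1,2-addition of a Grignard reagent suppresses enolisation, reduction and conjugate addition, and axial attack on the α face (opposite the axial C1 methyl, as in additions to steroidal 4-en-3-ones) should place the C4 hydroxyl β, with the minor epimer removed by chromatography.

Step 5
Reactants: 5 (2R,4aS)-2-isopropyl-4a,7-dimethyl-2,3,4,4a,5,6-hexahydronaphthalen-2-ol
Product: 7 all-cis triol (cis-decalin; OH on C4 C5 C6 all β; C7=C8 kept), via osmate ester TMEDA chelate 6 (not isolated)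
Conditions: OsO4 (1.05 equiv), TMEDA, CH2Cl2, −78 °C; then aq. Na2SO3, THF, reflux
Reagents that add atoms: osmium tetroxide O=[Os](=O)(=O)=O
Why: In this hydrogen-bond-directed dihydroxylation the OsO4·TMEDA complex accepts a hydrogen bond from the pseudoaxial C4β hydroxyl (isopropyl and C1 methyl pseudoequatorial in this half-chair), which should steer the suprafacial [3+2] addition to the neighbouring C5=C6 bond rather than C7=C8 and to the β face, setting C5 and C6 syn to C4-OH.

Step 6
Reactants: 7 all-cis triol
Product: 8 C5β-methanesulfonate of triol 7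
Conditions: MsCl, Et3N, CH2Cl2, −20 °C
Reagents that add atoms: methanesulfonyl chloride CS(=O)(=O)Cl
Why: Mesylation via sulfene reacts only with the single secondary, equatorial C5 hydroxyl, since the two flanking tertiary hydroxyls are inert at low temperature, and it leaves the C5 configuration unchanged.

Step 7
Reactants: 8 C5β-methanesulfonate of triol 7
Product: 10 trans-fused hydroxy enone (3-hydroxy-3-isopropyl-6,8a-dimethyl-2,3,3a,7,8,8a-hexahydroazulen-4(1H)-one; C1-CH3 β; C4-OH β; H5 α), via bis(diethylaluminium) alkoxide 9 (not isolated)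
Conditions: Et3Al (3 equiv), CH2Cl2, −78 to 0 °C; aq. potassium sodium tartrate
Reagents that add atoms: none
Why: Et3Al first converts both tertiary hydroxyls of 8 into diethylaluminium alkoxides (9) and then, bound to the sulfonate as a Lewis acid, pulls the C5 mesylate while the C6 alkoxide pushes, so the ring-fusion bond C6–C1 migrates to C5 in a concerted 1,2-shift and C6 becomes the carbonyl carbon. The closest known reaction type is the pinacol-type (semipinacol) rearrangement of 2-sulfonyloxy alcohols, both in its organoaluminium-promoted form and in its classical use for turning 9-hydroxydecal-1-yl sulfonates into hydroazulenones. No ring is closed by cyclisation: the shift of the one shared bond contracts ring A (six atoms, C1 to C6) to the cyclopentane C1–C2–C3–C4–C5 and at the same time expands ring B (six atoms) to the cycloheptenone C1–C5–C6–C7–C8–C9–C10. The only new stereocentre, C5, is set by inversion at the mesylate carbon (C1 enters on the α face anti to the β mesylate, leaving H5 α and a trans ring fusion), while C1 migrates with retention and C4 is untouched, so the all-cis array of 8 becomes the 1β-CH3, 4β-OH, 5α-H pattern of the target. The step needs C1 to migrate rather than C3 (push from O4) or C7: the equatorial C5–O bond is antiperiplanar only to C6–C1 and C4–C3, C7 is gauche, and of the two aligned bonds C6–C1 is favoured because C1 is quaternary whereas C3 is a CH2 group and because only the allylic C6 carbinol delivers a conjugated enone. Elimination and oxirane formation are excluded by the substrate (no hydrogen on C4 or C6, both neighbouring oxygens gauche to the leaving group), and the C4 oxygen stays bound to aluminium until the cold work-up, which protects the new aldol unit from retro-aldol cleavage.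

Step 8
Reactants: 10 trans-fused hydroxy enone
Product: 11 dauc-7-ene-4β,6α-diol
Conditions: Me4NBH(OAc)3, MeCN–AcOH, −25 °C
Reagents that add atoms: none
Why: In this Evans–Saksena reduction, ligand exchange at boron with the C4β hydroxyl and intramolecular hydride delivery to the β face of the C6 carbonyl, a face that a free hydride would find shielded by the axial C1 methyl, should give the equatorial 6α allylic alcohol by 1,2-reduction.

Step 9
Reactants: 11 dauc-7-ene-4β,6α-diol; 12 4-(benzyloxy)benzoyl chloride
Product: 13 6α-[4-(benzyloxy)benzoyloxy]dauc-7-en-4β-ol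
Conditions: Et3N, DMAP (cat.), CH2Cl2, rt
Reagents that add atoms: none
Why: DMAP-catalysed acyl transfer acylates the only secondary hydroxyl (C6α-OH) with retention while the hindered tertiary C4-OH stays free, and the benzyl ether keeps the phenol inert towards singlet oxygen and the dioxirane.

Step 10
Reactants: 13 6α-[4-(benzyloxy)benzoyloxy]dauc-7-en-4β-ol
Product: 15 6α-[4-(benzyloxy)benzoyloxy]dauc-8-ene-4β,7β-diol, via 7β-hydroperoxide 14 (not isolated)
Conditions: O2, tetraphenylporphyrin (cat.), visible light, CH2Cl2, −20 °C; then PPh3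
Reagents that add atoms: oxygen O=O
Why: This is a Schenck ene reaction followed by phosphine reduction: in the chair cycloheptene of 13 the carbocycle lies under the α face, so only the β face is open and only there do allylic hydrogens stand out of the alkene plane; the perepoxide opens at the more substituted C8 and takes hydrogen from C9 on the doubly substituted side of the alkene (cis effect, with H6 deactivated by the geminal acyloxy group), so oxygen should end on C7β and the double bond at C8=C9.

Step 11
Reactants: 15 6α-[4-(benzyloxy)benzoyloxy]dauc-8-ene-4β,7β-diol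
Product: 16 6α-[4-(benzyloxy)benzoyloxy]-8α,9α-epoxydaucane-4β,7β-diol
Conditions: dimethyldioxirane, acetone, 0 °C
Reagents that add atoms: dimethyldioxirane CC1(C)OO1
Why: This dioxirane epoxidation runs under steric control: with the alkene at C8=C9 the chair cycloheptene turns its carbocycle and the axial C1 methyl to the β side, the equatorial C7 hydroxyl lies near the alkene plane and is solvated by acetone (a poor director), so oxygen should be transferred to the open α face, anti to C7-OH, under neutral conditions.

Step 12
Reactants: 16 6α-[4-(benzyloxy)benzoyloxy]-8α,9α-epoxydaucane-4β,7β-diol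
Product: 17 6α-(4-hydroxybenzoyloxy)-8α,9α-epoxydaucane-4β,7β-diol (target)
Conditions: H2 (1 atm), Pd/C, EtOAc, rt
Reagents that add atoms: none
Why: Catalytic hydrogenolysis of the aryl benzyl ether frees the phenol under neutral conditions, so acyl migration between O6 and O7, Payne rearrangement and oxirane opening are not triggered and no stereocentre is touched.

**Compound list**
1 | (S)-4a-methyl-4,4a,5,6,7,8-hexahydronaphthalen-2(3H)-one | O=C1CC[C@]2(C)CCCCC2=C1 | starting material
2 | (S)-4a-methyl-4,4a,5,6-tetrahydronaphthalen-2(3H)-one | O=C1CC[C@]2(C)CCC=CC2=C1 | intermediate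
3 | (4aS,7S)-4a,7-dimethyl-4,4a,5,6,7,8-hexahydronaphthalen-2(3H)-one (major C8 epimer, methyl α) | O=C1CC[C@]2(C)CC[C@H](C)CC2=C1 | intermediate
4 | (S)-4a,7-dimethyl-4,4a,5,6-tetrahydronaphthalen-2(3H)-one | O=C1CC[C@]2(C)CCC(C)=CC2=C1 | intermediate
5 | (2R,4aS)-2-isopropyl-4a,7-dimethyl-2,3,4,4a,5,6-hexahydronaphthalen-2-ol (OH cis to the angular methyl) | CC(C)[C@]1(O)CC[C@]2(C)CCC(C)=CC2=C1 | intermediate
6 | cyclic C5,C6 osmate ester of 5 on the β face (hexavalent osmium, TMEDA chelate) | CC(C)[C@]1(O)CC[C@]2(C)CCC(C)=C[C@@]23O[Os](=O)(=O)O[C@@H]13.CN(C)CCN(C)C | intermediate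
7 | 2-isopropyl-4a,7-dimethyl-1,2,3,4,4a,5,6,8a-octahydronaphthalene-1,2,8a-triol, cis-fused, three OH and angular methyl all β | CC(C)[C@]1(O)CC[C@]2(C)CCC(C)=C[C@]2(O)[C@H]1O | intermediate
8 | C5β (naphthalene C1) methanesulfonate of 7 | CC(C)[C@]1(O)CC[C@]2(C)CCC(C)=C[C@]2(O)[C@H]1OS(C)(=O)=O | intermediate
9 | O4,O6-bis(diethylaluminium) alkoxide of 8 | CC(C)[C@]1(O[Al](CC)CC)CC[C@]2(C)CCC(C)=C[C@]2(O[Al](CC)CC)[C@H]1OS(C)(=O)=O | intermediate
10 | 3-hydroxy-3-isopropyl-6,8a-dimethyl-2,3,3a,7,8,8a-hexahydroazulen-4(1H)-one, trans-fused (4β-hydroxydauc-7-en-6-one) | CC(C)[C@]1(O)CC[C@]2(C)CCC(C)=CC(=O)[C@H]21 | intermediate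
11 | dauc-7-ene-4β,6α-diol | CC(C)[C@]1(O)CC[C@]2(C)CCC(C)=C[C@H](O)[C@H]21 | intermediate
12 | 4-(benzyloxy)benzoyl chloride | O=C(Cl)c1ccc(OCc2ccccc2)cc1 | starting material
13 | 6α-[4-(benzyloxy)benzoyloxy]dauc-7-en-4β-ol | CC(C)[C@]1(O)CC[C@]2(C)CCC(C)=C[C@H](OC(=O)c3ccc(OCc4ccccc4)cc3)[C@H]21 | intermediate
14 | 6α-[4-(benzyloxy)benzoyloxy]-7β-hydroperoxydauc-8-en-4β-ol | CC(C)[C@]1(O)CC[C@]2(C)CC=C(C)[C@@H](OO)[C@H](OC(=O)c3ccc(OCc4ccccc4)cc3)[C@H]21 | intermediate
15 | 6α-[4-(benzyloxy)benzoyloxy]dauc-8-ene-4β,7β-diol | CC(C)[C@]1(O)CC[C@]2(C)CC=C(C)[C@@H](O)[C@H](OC(=O)c3ccc(OCc4ccccc4)cc3)[C@H]21 | intermediate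
16 | 6α-[4-(benzyloxy)benzoyloxy]-8α,9α-epoxydaucane-4β,7β-diol | CC(C)[C@]1(O)CC[C@]2(C)C[C@@H]3O[C@]3(C)[C@@H](O)[C@H](OC(=O)c3ccc(OCc4ccccc4)cc3)[C@H]21 | intermediate
17 | 6α-(4-hydroxybenzoyloxy)-8α,9α-epoxydaucane-4β,7β-diol (CNP0290052.1) | CC(C)[C@]1(O)CC[C@]2(C)C[C@@H]3O[C@]3(C)[C@@H](O)[C@H](OC(=O)c3ccc(O)cc3)[C@H]21 | target

Total step count: 12. Longest linear sequence: 12 steps (from 1); 12 is purchased.

**Steps most likely to fail**

Step 5.
- What may go wrong: the osmium reagent may add to the less hindered C7=C8 bond or to the α face, or it may add only sluggishly to an alkene flanked by two fully substituted carbons.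
- Fallback: keep ring B saturated until after the rearrangement, so that only one alkene is offered to the reagent.
- It sets out from 3. Addition of i-PrMgCl/LaCl3·2LiCl gives the ring-B-saturated allylic alcohol F1. Directed osmylation with OsO4·TMEDA gives the saturated all-cis triol F2, and MsCl/Et3N gives its C5 mesylate F3.
- Et3Al then induces the same shift of C1 to give the saturated hydroxy ketone F4. IBX in DMSO dehydrogenates F4; only C7–C8 can be desaturated, because C5 has no hydrogen-bearing β-carbon.
- The fallback returns to the route at 10.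

Step 7.
- What may go wrong: the C4 alkoxide may compete as electron donor (shift of C3 instead of C1), the Lewis acid may ionise the tertiary allylic C6–O bond, or the aldol unit of the product may be lost by retro-aldol cleavage or dehydration.
- Fallback: leave a single donor oxygen and run the shift under purely anionic conditions.
- It sets out from 6, which is isolated by chromatography and used as a temporary diol protecting group. TESOTf/2,6-lutidine silylates the only free hydroxyl to give the C4-O-triethylsilyl osmate ester F5.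
- Aqueous Na2SO3 releases the C4-O-triethylsilyl 5,6-diol F6, and MsCl/Et3N gives the mesylate F7. KOt-Bu in THF at low temperature then triggers the shift from the sole free C6 alkoxide to the silyl-protected enone F8.
- HF·pyridine removes the silyl group, and the fallback returns to the route at 10.

Step 10.
- What may go wrong: hydrogen may be abstracted from the C8 methyl group (exocyclic alkene) or from C6, or facial control of the ene reaction may be poor.
- Fallback: an ionic route through a C7 ketone.
- It sets out from 13. Epoxidation of the open β face with dimethyldioxirane gives the 7β,8β-epoxide F9. Meinwald rearrangement with BF3·OEt2 (tertiary C8 cation, 1,2-hydride shift from C7) gives the C7 ketone F10.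
- IBX dehydrogenation towards C9 gives the C7 enone F11. Luche reduction (NaBH4, CeCl3·7H2O) from the open α face then gives the 7β-alcohol.
- The fallback returns to the route at 15.

**Further compounds**
F1 | step 5 | 2-isopropyl-4a,7-dimethyl-2,3,4,4a,5,6,7,8-octahydronaphthalen-2-ol (C4-OH β, C8-CH3 α) | CC(C)[C@]1(O)CC[C@]2(C)CC[C@H](C)CC2=C1
F2 | step 5 | ring-B-saturated all-cis triol (C4, C5, C6-OH β, C8-CH3 α) | CC(C)[C@]1(O)CC[C@]2(C)CC[C@H](C)C[C@]2(O)[C@H]1O
F3 | step 5 | C5β-methanesulfonate of F2 | CC(C)[C@]1(O)CC[C@]2(C)CC[C@H](C)C[C@]2(O)[C@H]1OS(C)(=O)=O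
F4 | step 5 | 4β-hydroxydaucan-6-one (trans-fused, C8-CH3 α) | CC(C)[C@]1(O)CC[C@]2(C)CC[C@H](C)CC(=O)[C@H]21
F5 | step 7 | C4-O-triethylsilyl derivative of osmate ester 6 | CC(C)[C@]1(O[Si](CC)(CC)CC)CC[C@]2(C)CCC(C)=C[C@@]23O[Os](=O)(=O)O[C@@H]13.CN(C)CCN(C)C
F6 | step 7 | C4-O-triethylsilyl ether of triol 7 | CC(C)[C@]1(O[Si](CC)(CC)CC)CC[C@]2(C)CCC(C)=C[C@]2(O)[C@H]1O
F7 | step 7 | C5β-methanesulfonate of F6 | CC(C)[C@]1(O[Si](CC)(CC)CC)CC[C@]2(C)CCC(C)=C[C@]2(O)[C@H]1OS(C)(=O)=O
F8 | step 7 | C4-O-triethylsilyl ether of enone 10 | CC(C)[C@]1(O[Si](CC)(CC)CC)CC[C@]2(C)CCC(C)=CC(=O)[C@H]21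
F9 | step 10 | 6α-[4-(benzyloxy)benzoyloxy]-7β,8β-epoxydaucan-4β-ol | CC(C)[C@]1(O)CC[C@]2(C)CC[C@@]3(C)O[C@H]3[C@H](OC(=O)c3ccc(OCc4ccccc4)cc3)[C@H]21
F10 | step 10 | 6α-[4-(benzyloxy)benzoyloxy]-4β-hydroxydaucan-7-one (C8-CH3 β) | CC(C)[C@]1(O)CC[C@]2(C)CC[C@@H](C)C(=O)[C@H](OC(=O)c3ccc(OCc4ccccc4)cc3)[C@H]21
F11 | step 10 | 6α-[4-(benzyloxy)benzoyloxy]-4β-hydroxydauc-8-en-7-one | CC(C)[C@]1(O)CC[C@]2(C)CC=C(C)C(=O)[C@H](OC(=O)c3ccc(OCc4ccccc4)cc3)[C@H]21
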